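**Strategy**

Numbering: C1 (quaternary, CH3), C2 (CHOAc), C3, C4 (C(OH)iPr), C5 (ring-fusion CH), C6 (CH–O-aroyl), C7–C10. The route rests on disconnecting C4–C5 of the cyclopentane ring C1–C5: C4–OH and the C6 oxygen are a β-hydroxy ketone pair, so the ring is the aldol of a C6-ketone enolate (C5) with an isopropyl ketone on a chain at C1. The key step, a SmI2-promoted Reformatsky-type aldol, closes this ring onto the finished seven-membered ring and sets C4 and the trans ring fusion (C5) in one operation. Its precursor is a monocyclic 7-bromocyclohept-2-enone bearing a 1-acetoxy-4-methyl-3-oxopentyl chain on its quaternary carbon.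

Key step: step 9

Remark: α is the face of the C1 methyl group, β the opposite face; C8 is the methyl-bearing oxirane carbon and C9 the oxirane CH.
Remark: the oxirane is treated as a functional group put on the completed carbon skeleton (two carbocycles); the trichlorosilyl enol ether of 3-methylbutan-2-one (step 7) is a reagent made beforehand from the commercial ketone.

**Route**

Step 1
Reactants: 1 3-methylcyclohex-2-en-1-one
Product: 2 (±)-3,6-dimethylcyclohex-2-en-1-one
Conditions: LiN(iPr)2, THF, −78 °C; CH3I, −78 to 0 °C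
Reagents that add atoms: iodomethane CI
Why: Kinetic α′-deprotonation gives the cross-conjugated lithium enolate, which is C-methylated (enolate alkylation); the new stereocentre is removed in step 2.

Step 2
Reactants: 2 (±)-3,6-dimethylcyclohex-2-en-1-one
Product: 3 [(2,5-dimethylcyclohexa-1,5-dien-1-yl)oxy]trimethylsilane
Conditions: LiN(iPr)2, THF, −78 °C; Me3SiCl
Reagents that add atoms: chlorotrimethylsilane C[Si](C)(C)Cl
Why: A second kinetic α′-deprotonation removes the tertiary C6–H and O-silylation traps the cross-conjugated enolate as the 2-silyloxy diene (silyl enol ether formation).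

Step 3
Reactants: 3 [(2,5-dimethylcyclohexa-1,5-dien-1-yl)oxy]trimethylsilane
Product: 4 (±)-[(3,6-dimethylbicyclo[4.1.0]hept-2-en-1-yl)oxy]trimethylsilane
Conditions: Et2Zn, CH2I2, CH2Cl2, 0 °C
Reagents that add atoms: diiodomethane ICI
Why: The Furukawa variant of the Simmons–Smith cyclopropanation should attack the electron-rich silyl enol ether double bond in preference to the conjugated trisubstituted alkene.

Step 4
Reactants: 4 (±)-[(3,6-dimethylbicyclo[4.1.0]hept-2-en-1-yl)oxy]trimethylsilane
Product: 6 3,6-dimethylcyclohepta-2,6-dien-1-one, via 6-chloro-3,6-dimethylcyclohept-2-en-1-one 5 (not isolated)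
Conditions: FeCl3, DMF, 0 °C; then NaOAc, MeOH, reflux
Reagents that add atoms: none
Why: Saegusa-type oxidative ring expansion: FeCl3 opens the siloxycyclopropane at the internal bond to the tertiary β-keto radical, which is chlorinated, and acetate-induced E1cB loss of HCl should give the symmetric cross-conjugated dienone.

Step 5
Reactants: 6 3,6-dimethylcyclohepta-2,6-dien-1-one
Product: 9 (6R)-7-bromo-3,6-dimethyl-6-vinylcyclohept-2-en-1-one (both C7 epimers), via dimethylaluminium dienolate 7 (not isolated), via trimethylsilyl dienol ether 8 (not isolated)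
Conditions: CH2=CHMgBr + Me2AlCl (gives Me2Al(CH=CH2)), CuTC (copper thiophene-2-carboxylate, cat.), (R,R)-N,N-bis[1-(naphthalen-2-yl)ethyl]-P,P-diphenylphosphinous amide (SimplePhos-type ligand, cat.; enantiomer chosen for the (S)-configured vinyl adduct), Et2O, −30 °C; then Me3SiOTf, −30 to 0 °C; then N-bromosuccinimide, THF, −78 °C
Reagents that add atoms: dimethyl(vinyl)aluminium C=C[Al](C)C; N-bromosuccinimide O=C1CCC(=O)N1Br
Why: Copper-catalysed asymmetric conjugate addition of an alkenylalane desymmetrises the dienone (the two β-carbons are homotopic), the chiral ligand setting the quaternary centre C1, and the regiodefined enolate is silylated and brominated at the α′-carbon (future C5), whose configuration is irrelevant.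

Step 6
Reactants: 9 (6R)-7-bromo-3,6-dimethyl-6-vinylcyclohept-2-en-1-one
Product: 10 (1R)-2-bromo-1,5-dimethyl-3-oxocyclohept-4-ene-1-carbaldehyde (both C2 epimers)
Conditions: O3, CH2Cl2/MeOH, −78 °C, stopped when the vinyl group is consumed; Me2S
Reagents that add atoms: ozone [O-][O+]=O
Why: Ozonolysis should cleave the electron-rich monosubstituted alkene much faster than the electron-poor enone double bond, giving the non-enolisable aldehyde (future C2) without touching C1.

Step 7
Reactants: 10 (1R)-2-bromo-1,5-dimethyl-3-oxocyclohept-4-ene-1-carbaldehyde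
Product: 11 (6R)-7-bromo-6-[(1R)-1-hydroxy-4-methyl-3-oxopentyl]-3,6-dimethylcyclohept-2-en-1-one (both C7 epimers)
Conditions: CH2=C(OSiCl3)CH(CH3)2, (4R,5R)-1,3-dimethyl-4,5-diphenyl-2-(piperidin-1-yl)-1,3,2-diazaphospholidine 2-oxide (cat.; enantiomer chosen for the (R)-carbinol), CH2Cl2, −78 °C; cold aq NaHCO3
Reagents that add atoms: trichloro[(3-methylbut-1-en-2-yl)oxy]silane C=C(O[Si](Cl)(Cl)Cl)C(C)C
Why: Lewis-base-catalysed aldol addition of a methyl-ketone trichlorosilyl enolate through a closed siliconate transition state is chemoselective for the aldehyde, and the chiral phosphoramide (reagent control) sets C2.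

Step 8
Reactants: 11 (6R)-7-bromo-6-[(1R)-1-hydroxy-4-methyl-3-oxopentyl]-3,6-dimethylcyclohept-2-en-1-one
Product: 12 (1R)-1-[(1R)-2-bromo-1,5-dimethyl-3-oxocyclohept-4-en-1-yl]-4-methyl-3-oxopentyl acetate (both epimers at CHBr)
Conditions: Ac2O, pyridine, DMAP (cat.), CH2Cl2, 0 °C
Reagents that add atoms: acetic anhydride CC(=O)OC(C)=O
Why: DMAP-catalysed acylation installs the final C2 acetate early, which also keeps the C2 oxygen from bridging to the metal in step 9 and from forming a hemiketal with the C6 ketone.

Step 9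
Reactants: 12 (1R)-1-[(1R)-2-bromo-1,5-dimethyl-3-oxocyclohept-4-en-1-yl]-4-methyl-3-oxopentyl acetate
Product: 14 (1R,3S,3aS,8aS)-3-hydroxy-6,8a-dimethyl-4-oxo-3-(propan-2-yl)-1,2,3,3a,4,7,8,8a-octahydroazulen-1-yl acetate (trans-fused), via diiodosamarium dienolate 13 (not isolated)
Conditions: SmI2 (2.2 equiv), THF, −78 to −20 °C; aq NH4Cl
Reagents that add atoms: none
Why: Two single-electron transfers from SmI2 cleave the C5–Br bond and give the trivalent samarium dienolate 13 regiospecifically at C5, which adds to the isopropyl ketone C4 through a closed, samarium-bridged Zimmerman–Traxler-type transition state; the closest known reaction type is the SmI2-promoted intramolecular Reformatsky-type aldol of α-bromo ketones. The cyclopentane C1–C5 closes in the 5-(enolexo)-exo-trig mode onto the existing seven-membered ring. C4 is controlled by the C2 stereocentre and the angular methyl: the isopropyl group should take the pseudo-equatorial position cis to the 2-acetoxy group and away from the C1 methyl, which places the C4 oxygen on the α face. C5 is controlled by the samarium bridge between the C4 and C6 oxygens, which holds the C4 oxygen and C6 cis on the new ring and so puts H-5 trans to the C1 methyl (trans fusion); reversibility of the samarium aldolate should let any strained cis-fused adduct funnel to this chelated isomer. The step needs chemoselective reduction of C–Br beside the enone, the ketone and the acetate, secured by the much faster electron transfer to an α-bromo ketone at −78 °C without HMPA, and enolate formation at C5 rather than C7 or C3, secured by the position of the bromine. No base is present, so the β-acetoxy ketone should not eliminate.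

Step 10
Reactants: 14 (1R,3S,3aS,8aS)-3-hydroxy-6,8a-dimethyl-4-oxo-3-(propan-2-yl)-1,2,3,3a,4,7,8,8a-octahydroazulen-1-yl acetate
Product: 16 (1R,3S,3aS,8aS)-3-hydroxy-6,8a-dimethyl-4-oxo-3-(propan-2-yl)-1,2,3,3a,4,5,8,8a-octahydroazulen-1-yl acetate, via bis(trimethylsilyl) dienol ether 15 (not isolated)
Conditions: Me3SiOTf, Et3N, CH2Cl2, 0 °C to rt; then Bu4NF, AcOH, THF, −78 °C
Reagents that add atoms: none
Why: Deconjugation by kinetic protonation: γ-deprotonation at C9 (H-5 lies between two quaternary carbons) gives the linear silyl dienol ether, and fluoride release of the dienolate with acetic acid present should protonate C7 (α), leaving the C8=C9 alkene and the C5 configuration untouched.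

Step 11
Reactants: 16 (1R,3S,3aS,8aS)-3-hydroxy-6,8a-dimethyl-4-oxo-3-(propan-2-yl)-1,2,3,3a,4,5,8,8a-octahydroazulen-1-yl acetate
Product: 17 (1R,3S,3aR,4R,8aS)-3,4-dihydroxy-6,8a-dimethyl-3-(propan-2-yl)-1,2,3,3a,4,5,8,8a-octahydroazulen-1-yl acetate
Conditions: Me4NBH(OAc)3, AcOH/MeCN, −20 °C
Reagents that add atoms: none
Why: Evans–Saksena reduction: the acetoxyborohydride bound to the C4 α-hydroxyl delivers hydride intramolecularly to the α face of the C6 carbonyl, which should give the 6β-alcohol (anti-1,3-diol).

Step 12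
Reactants: 17 (1R,3S,3aR,4R,8aS)-3,4-dihydroxy-6,8a-dimethyl-3-(propan-2-yl)-1,2,3,3a,4,5,8,8a-octahydroazulen-1-yl acetate
Product: 18 2β-acetoxy-8β,9β-epoxydaucane-4α,6β-diol (1α-methyl, 5β-H)
Conditions: VO(acac)2 (cat.), t-BuOOH, CH2Cl2, 0 °C to rt
Reagents that add atoms: tert-butyl hydroperoxide CC(C)(C)OO
Why: Hydroxyl-directed epoxidation: the homoallylic 6β-hydroxyl should deliver the vanadium-bound peroxide to the β face of C8=C9, which is also the face away from the angular methyl.

Step 13
Reactants: 18 2β-acetoxy-8β,9β-epoxydaucane-4α,6β-diol, 19 4-methoxybenzoyl chloride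
Product: 20 2β-acetoxy-8β,9β-epoxy-4α-hydroxydaucan-6β-yl 4-methoxybenzoate (target, CNP0317703.1)
Conditions: Et3N, DMAP (cat.), CH2Cl2, 0 °C to rt
Reagents that add atoms: none
Why: DMAP-catalysed acylation should esterify the only secondary hydroxyl (C6) while the tertiary C4 hydroxyl stays free and the basic medium spares the oxirane.

**Compound list**

1 | 3-methylcyclohex-2-en-1-one | CC1=CC(=O)CCC1 | starting material
2 | (±)-3,6-dimethylcyclohex-2-en-1-one | CC1=CC(=O)C(C)CC1 | intermediate
3 | [(2,5-dimethylcyclohexa-1,5-dien-1-yl)oxy]trimethylsilane | CC1=CC(O[Si](C)(C)C)=C(C)CC1 | intermediate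
4 | (±)-[(3,6-dimethylbicyclo[4.1.0]hept-2-en-1-yl)oxy]trimethylsilane | CC1=CC2(O[Si](C)(C)C)CC2(C)CC1 | intermediate
5 | (±)-6-chloro-3,6-dimethylcyclohept-2-en-1-one | CC1=CC(=O)CC(C)(Cl)CC1 | intermediate (not isolated)
6 | 3,6-dimethylcyclohepta-2,6-dien-1-one | CC1=CC(=O)C=C(C)CC1 | intermediate
7 | dimethylaluminium (3R)-3,6-dimethyl-3-vinylcyclohepta-1,6-dien-1-olate | C[Al](C)OC1=C[C@@](C)(C=C)CCC(C)=C1 | intermediate (not isolated)
8 | [(3R)-3,6-dimethyl-3-vinylcyclohepta-1,6-dien-1-yl]oxy(trimethyl)silane | C[Si](C)(C)OC1=C[C@@](C)(C=C)CCC(C)=C1 | intermediate (not isolated)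
9 | (6R)-7-bromo-3,6-dimethyl-6-vinylcyclohept-2-en-1-one, both C7 epimers | O=C1C=C(C)CC[C@](C)(C=C)C1Br | intermediate
10 | (1R)-2-bromo-1,5-dimethyl-3-oxocyclohept-4-ene-1-carbaldehyde, both C2 epimers | O=C1C=C(C)CC[C@](C)(C=O)C1Br | intermediate
11 | (6R)-7-bromo-6-[(1R)-1-hydroxy-4-methyl-3-oxopentyl]-3,6-dimethylcyclohept-2-en-1-one, both C7 epimers | O=C1C=C(C)CC[C@](C)([C@H](O)CC(=O)C(C)C)C1Br | intermediate
12 | (1R)-1-[(1R)-2-bromo-1,5-dimethyl-3-oxocyclohept-4-en-1-yl]-4-methyl-3-oxopentyl acetate, both CHBr epimers | O=C1C=C(C)CC[C@](C)([C@H](OC(C)=O)CC(=O)C(C)C)C1Br | intermediate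
13 | diiodosamarium dienolate of debrominated 12 (trivalent samarium, enolate carbon C5) | CC(C)C(=O)C[C@@H](OC(C)=O)[C@@]1(C)CCC(C)=CC(O[Sm](I)I)=C1 | intermediate (not isolated)
14 | (1R,3S,3aS,8aS)-3-hydroxy-6,8a-dimethyl-4-oxo-3-(propan-2-yl)-1,2,3,3a,4,7,8,8a-octahydroazulen-1-yl acetate | O=C1C=C(C)CC[C@]2(C)[C@H](OC(C)=O)C[C@](O)(C(C)C)[C@@H]12 | intermediate
15 | 6,8a-dimethyl-3-(propan-2-yl)-3,4-bis[(trimethylsilyl)oxy]-1,2,3,3a,8,8a-hexahydroazulen-1-yl acetate (configuration as in 14) | C[Si](C)(C)OC1=CC(C)=CC[C@]2(C)[C@H](OC(C)=O)C[C@](O[Si](C)(C)C)(C(C)C)[C@@H]12 | intermediate (not isolated)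
16 | (1R,3S,3aS,8aS)-3-hydroxy-6,8a-dimethyl-4-oxo-3-(propan-2-yl)-1,2,3,3a,4,5,8,8a-octahydroazulen-1-yl acetate | O=C1CC(C)=CC[C@]2(C)[C@H](OC(C)=O)C[C@](O)(C(C)C)[C@@H]12 | intermediate
17 | (1R,3S,3aR,4R,8aS)-3,4-dihydroxy-6,8a-dimethyl-3-(propan-2-yl)-1,2,3,3a,4,5,8,8a-octahydroazulen-1-yl acetate | O[C@@H]1CC(C)=CC[C@]2(C)[C@H](OC(C)=O)C[C@](O)(C(C)C)[C@@H]12 | intermediate
18 | 2β-acetoxy-8β,9β-epoxydaucane-4α,6β-diol (1α-methyl, 5β-H) | O[C@@H]2C[C@]3(C)O[C@@H]3C[C@]3(C)[C@H](OC(C)=O)C[C@](O)(C(C)C)[C@@H]23 | intermediate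
19 | 4-methoxybenzoyl chloride | COc1ccc(C(Cl)=O)cc1 | starting material
20 | 2β-acetoxy-8β,9β-epoxy-4α-hydroxydaucan-6β-yl 4-methoxybenzoate (CNP0317703.1) | COc1ccc(C(=O)O[C@@H]2C[C@]3(C)O[C@@H]3C[C@]3(C)[C@H](OC(C)=O)C[C@](O)(C(C)C)[C@@H]23)cc1 | target

**Step count and risks**

Total step count: 13. Longest linear sequence: 13.

Steps most likely to fail:

1. Step 9 (key step). The ring closure may show poor facial selectivity, giving the cis-fused junction or the C4 epimer, and SmI2 may over-reduce the enone. The fallback replaces the chelated reductive closure by an open-transition-state closure followed by thermodynamic equilibration. It sets out from 12: reductive silylation (Zn, Me3SiCl, MeCN) should give the trimethylsilyl dienol ether F1. A Mukaiyama aldol (TiCl4, CH2Cl2, −78 °C) then closes the cyclopentane, expected mainly as the cis-fused C5 epimer F2. Magnesium-mediated retro-aldol/aldol equilibration (MgBr2·OEt2, iPr2NEt, CH2Cl2) should convert F2 into the chelate-stabilised trans-fused isomer, coming back to the route at 14.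

2. Step 10. The kinetically formed β,γ-enone may slip back into conjugation during protonation or work-up, and γ-deprotonation may occur at the C8 methyl. The fallback traps the deconjugated ketone by reduction and then re-oxidises. It sets out from 14, which is silylated as before to 15. Treating 15 with NaBH4 in EtOH at 0 °C releases the dienolate, protonates it at C7 and reduces the ketone at once, giving the homoallylic alcohol as a C6-epimer mixture F3. Buffered Dess–Martin oxidation (NaHCO3, CH2Cl2) then returns the β,γ-enone without conjugation, coming back to the route at 16.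

3. Step 5. The desymmetrising vinyl transfer to the cross-conjugated dienone may be slow or poorly enantioselective, and bromination of the weakly nucleophilic aluminium enolate may be inefficient. The fallback uses iminium organocatalysis with nitromethane as a formyl-anion equivalent. It sets out from 6: high-pressure addition of nitromethane with a 9-amino-9-deoxy-epi-cinchona primary amine and benzoic acid should give (S)-3,6-dimethyl-6-(nitromethyl)cyclohept-2-en-1-one F4. A Nef reaction (NaOMe, MeOH; then TiCl3, NH4OAc buffer) gives (1S)-1,5-dimethyl-3-oxocyclohept-4-ene-1-carbaldehyde F5. Kinetic α′-silylation (Me3SiOTf, Et3N, −78 °C) gives the silyl dienol ether F6, which is brominated with N-bromosuccinimide, coming back to the route at 10.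

**Further compounds**

F1 | step 9 | (1R)-1-[(1S)-1,5-dimethyl-3-[(trimethylsilyl)oxy]cyclohepta-2,4-dien-1-yl]-4-methyl-3-oxopentyl acetate | CC(C)C(=O)C[C@@H](OC(C)=O)[C@@]1(C)CCC(C)=CC(O[Si](C)(C)C)=C1
F2 | step 9 | cis-fused C5 epimer of 14 (5α-H) | O=C1C=C(C)CC[C@]2(C)[C@H](OC(C)=O)C[C@](O)(C(C)C)[C@H]12
F3 | step 10 | C6-epimer mixture of 17 | OC1CC(C)=CC[C@]2(C)[C@H](OC(C)=O)C[C@](O)(C(C)C)[C@@H]12
F4 | step 5 | (S)-3,6-dimethyl-6-(nitromethyl)cyclohept-2-en-1-one | O=C1C=C(C)CC[C@](C)(C[N+](=O)[O-])C1
F5 | step 5 | (1S)-1,5-dimethyl-3-oxocyclohept-4-ene-1-carbaldehyde | O=C1C=C(C)CC[C@](C)(C=O)C1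
F6 | step 5 | 1,5-dimethyl-3-[(trimethylsilyl)oxy]cyclohepta-2,4-diene-1-carbaldehyde (configuration as in F5) | C[Si](C)(C)OC1=C[C@@](C)(C=O)CCC(C)=C1
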